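## Compound numbers used throughout

1 vanillin · 2 its triisopropylsilyl ether · 3 the dimethyl acetal of 2 · 4 methyl 3,4-dihydroxybenzoate · 5 racemic 2-aryl-1,3-benzodioxole ester · 6 tert-butyl diazoacetate · 7 oxonium ylide (not isolated) · 8 ring-opened zwitterion (not isolated) · 9 trans diester · 10 diol · 11 aldehyde · 12 arylidenemalonic acid (not isolated) · 13 silylated cinnamic acid · 14 target.

## Analysis of the target

Compound 14 is a 2,3-dihydro-1,4-benzodioxine: a dioxane ring (O1, C2, C3, O4, C4a, C8a) fused to benzene ring A. It carries a 4-hydroxy-3-methoxyphenyl group (ring C) on C2, a hydroxymethyl group on C3 and an (E)-acrylic acid on C6. C2 and C3 are the only stereocentres, both R, with aryl and hydroxymethyl trans, the diequatorial and more stable arrangement of the half-chair. The two ring oxygens are not equivalent: O1, which holds the benzylic carbon C2, is para to the acrylic acid, while O4, which holds C3, is meta to it. The isomer with the heterocycle turned round is the usual by-product of catechol-based routes. The C2–O1 bond is a para-hydroxybenzyl aryl ether, so with the ring C phenol free it can ionise to a quinone methide under acid or base, which endangers C2 and the ring. The cinnamic acid excludes hydrogenolysis, and the free phenol excludes late oxidants. The difficulty is to set two adjacent stereocentres absolutely on a ring that has no other chirality, and at the same time to tell O1 from O4. The strategy rests on one feature: taking out C3 with its substituent leaves O1–C2(aryl)–O4, the acetal of a catechol with vanillin. This is a 2-aryl-1,3-benzodioxole in which an acceptor at C6 already makes O4 the more basic oxygen, so the dioxane is the product of inserting one carbon into the O4–C2 bond.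

## Retrosynthetic reasoning

**14 from 13 (O–Si bond).** The ring C phenol is released last. While it is a silyl ether the oxygen cannot be deprotonated and is a weaker donor, so the C2–O1 bond is safe in the basic and hot steps before it. A triisopropylsilyl ether is chosen over a smaller silyl ether because it must pass an acid-catalysed acetal exchange at 110 °C, an aluminium hydride and hot pyridine. The forward step only has to break Si–O without enough base strength to open the ring.

**13 from 11 (Cα=Cβ of the side chain).** A Knoevenagel–Doebner transform, through diacid 12, leads back to aldehyde 11. The cut is made here because the aldehyde carbon is then a ring A carboxyl carbon that can be present from the first step. The acid arrives free, so no ester hydrolysis is needed next to the latent phenol, and decarboxylation gives the E alkene.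

**11 from 10, and 10 from 9 (oxidation levels).** Both CH2OH groups of 10 are traced to esters in 9, so one hydride reduction makes both. They are then distinguished because only the one on ring A is benzylic. The esters are not spectators: the ring A ester is the acceptor that differentiates O1 from O4 in the key step, and the ester on C3 is what makes C3 a carbene carbon.

**9 from 5 and 6 (O4–C3 and C2–C3).** This is the key disconnection. Removing C3 as the carbene carbon of 6 collapses the dioxane to the benzodioxole 5. Other cuts of the heterocycle break C–O bonds and need the two catechol oxygens separated by protecting groups and both stereocentres built on an open chain. This cut instead uses an acetal made from both oxygens at once and leaves the choice between them to electronics. Forward, the carbene must bond to O4 and not O1 (ylide 7), C2 must move from O4 to C3 through the ion pair 8, and a chiral catalyst must set C3 and C2 trans and in the right absolute sense. The gain is one ring, two skeletal bonds and two stereocentres in one step from a precursor three steps from purchased material.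

**5 from 3 and 4 (both acetal C–O bonds).** Acetal exchange between the dimethyl acetal 3 and the catechol 4 has no regiochemistry to control. The acetal carbon becomes a stereocentre and 5 is racemic, which is accepted because that centre is planar in 8.

**3 from 2, and 2 from 1.** The dimethyl acetal is the activated form of aldehyde 2 for exchange with a weakly nucleophilic catechol. Compound 2 is vanillin 1 with its phenol silylated.

## Alternatives that were turned down

**Alternative 1:** amine-catalysed aldol condensation and oxa-Michael cascade.
- **Disconnection:** C2–C3 and O1–C2, back to aryloxyacetaldehyde A2 (the acetaldehyde unit on O4, O1 free, acrylate present as its methyl ester) and vanillin acetate A3.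
- **Key step:** the enamine of A2 with a chiral primary amine salt condenses with A3 to form C2–C3. The iminium ion of the resulting unsaturated aldehyde then takes up the ring A phenol at C2 in a 6-endo-trig oxa-Michael addition to give aldehyde A1.
- **For:** ring, both stereocentres and the whole carbon skeleton arise in one metal-free operation. With the acrylate in place, only a carbonyl reduction and one hydrolysis would follow, so after the key step it is shorter than the chosen route (two steps against four).
- **Against:**
  - A2 can only be made by alkylating the less acidic hydroxyl (meta to the acrylate) of its catechol precursor, so the O1/O4 problem returns as a protecting-group problem.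
  - A2 is an unhindered α-aryloxy aldehyde that self-condenses, and A3 is a weak acceptor.
  - In A1, C3 is α to a formyl group and C2 is β to it with an aryloxide as leaving group. Under the amine both centres stay in equilibrium through enamine formation and retro-oxa-Michael opening, so kinetically set enantiopurity may not last.
  - The acrylate is a second Michael acceptor for amine and phenol.
  - The final hydrolysis liberates the phenoxide under base.
- **Comparison:** both key steps lack direct precedent, and Alternative 1 is stronger on step economy. The chosen route offers a key product (9) that is a tert-butyl ester, is formed under neutral conditions and is reduced at once. Its precursor needs no regioselective phenol alkylation.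

**Alternative 2:** oxidative phenol dearomatisation to forge the aryl ether.
- **Disconnection:** the O1–C8a aryl ether bond, back to the open-chain phenol A5. This is a resorcinol monoether that carries the complete C2–C3 chain on O4, with both stereocentres set, the primary alcohol as a pivalate and the ring C phenol as a tosylate.
- **Key step:** a hypervalent iodine diacetate oxidises the phenol of A5. The benzylic hydroxyl attacks C8a, para to the phenol oxygen, and the dienone tautomerises to the benzodioxan-6-ol A4.
- **For:** both stereocentres come from dependable open-chain methods and are not touched, since the benzylic oxygen is the nucleophile and C2 keeps its configuration. No catechol has to be differentiated. The tosylate shields ring C from the oxidant. On stereochemical security this is stronger than the chosen route.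
- **Against:**
  - The nucleophile must add at a C–H position, and A4 is a 4-alkoxyphenol that is oxidised more easily than A5, so over-oxidation to quinone-type products is built in.
  - Closure at C5, ortho to the phenol, also gives a six-membered ring.
  - The C6 oxygen must then be exchanged for the acrylic acid (aryl triflate, Heck coupling).
  - Three protecting groups must be removed, and the tosylate needs hot base at a base-labile benzylic ether.
  - The route is long: the asymmetric synthesis of A5, then at least five steps after the ring closure.
- **Comparison:** the chosen route carries the C6 carbon from the start and makes ring and stereocentres together. It pays for this with an unproven enantioselective step.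

**Alternative 3:** stereoconvergent para-quinone methide ring closure.
- **Disconnection:** the O1–C2 bond, back to the diol-phenol A7. This is a C3-defined aryl glyceryl ether on O4, either epimer at the benzylic carbon, with a tert-butyl ether on the primary oxygen and the aldehyde masked as a dioxolane.
- **Key step:** anhydrous acid ionises the benzylic alcohol of A7 to the para-quinone methide. The ring A phenol adds to C2 and the dioxane closes as the trans isomer A6.
- **For:** only C3 needs absolute control. C2 is corrected thermodynamically, and the closure has close analogy in this class of compounds. On reliability of the ring-forming event and on diastereocontrol it is stronger than the chosen route.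
- **Against:**
  - A7 needs an enantioselective construction of the C3–O4 bond on the less acidic catechol oxygen, with the other oxygen protected.
  - Three different protecting groups are needed.
  - The ionisation releases water in the presence of acid and a dioxolane.
  - The tert-butyl ether must finally be removed with strong acid beside the para-hydroxybenzyl ether.
  - The route is clearly longer.
- **Comparison:** the chosen route offers brevity (three simple steps to the precursor) and catalytic creation of both stereocentres. The logic of Alternative 3 is kept as the fallback for the key step.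

Key step: step 4

## Remarks before the steps

- The locants O1, C2, C3, O4 and C6 of the target are used for every benzodioxane in the text and in the names, so C2 is always the aryl-bearing carbon. The descriptor at C3 is S while C3 carries a carbonyl group and R once it carries CH2OH, without any change in space.
- Assumption: the sense of induction of the copper–bisoxazoline catalyst in step 4 cannot be predicted with confidence. The route is written for the ligand enantiomer that gives 9 as drawn.
- The phenol is carried as a triisopropylsilyl ether, not a smaller silyl ether, for stability in steps 3, 5 and 7.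

## Route

**Step 1**
Reactants: 1 vanillin (4-hydroxy-3-methoxybenzaldehyde)
Product: 2 3-methoxy-4-(triisopropylsilyloxy)benzaldehyde
Conditions: i-Pr3SiCl, imidazole, DMF, 23 °C
Reagents that add atoms: triisopropylsilyl chloride, CC(C)[Si](Cl)(C(C)C)C(C)C
Why: Silylation of a phenol with a silyl chloride and imidazole; the hindered aryl silyl ether is stable to the acid, hydride and amine conditions ahead and leaves with fluoride at the end.

**Step 2**
Reactants: 2 3-methoxy-4-(triisopropylsilyloxy)benzaldehyde
Product: 3 [4-(dimethoxymethyl)-2-methoxyphenoxy]triisopropylsilane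
Conditions: HC(OMe)3, PPTS (cat.), MeOH, 23 °C; Et3N quench
Reagents that add atoms: trimethyl orthoformate, COC(OC)OC
Why: Acid-catalysed acetalisation of an aromatic aldehyde with the orthoformate as water scavenger; the aryl silyl ether tolerates PPTS in methanol, and the acetal ionises far more readily than the aldehyde in the exchange that follows.

**Step 3**
Reactants: 3 [4-(dimethoxymethyl)-2-methoxyphenoxy]triisopropylsilane; 4 methyl 3,4-dihydroxybenzoate
Product: 5 methyl 2-[3-methoxy-4-(triisopropylsilyloxy)phenyl]-1,3-benzodioxole-5-carboxylate (racemic at the acetal carbon)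
Conditions: PPTS (cat.), toluene, reflux, condensate returned through 4 Å MS to remove MeOH; Et3N quench
Reagents that add atoms: none
Why: Acid-catalysed transacetalisation: 3 ionises to a para-silyloxy-stabilised oxocarbenium ion that is captured by one catechol hydroxyl and, after loss of the second methanol, by its neighbour, and removal of methanol drives the equilibrium with the electron-poor catechol. The acetal carbon becomes a stereocentre and is formed racemic, which is accepted because step 4 passes through a species in which it is planar.

**Step 4**
Reactants: 5 methyl 2-[3-methoxy-4-(triisopropylsilyloxy)phenyl]-1,3-benzodioxole-5-carboxylate; 6 tert-butyl diazoacetate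
Product: 9 3-tert-butyl 6-methyl (2R,3S)-2-[3-methoxy-4-(triisopropylsilyloxy)phenyl]-2,3-dihydro-1,4-benzodioxine-3,6-dicarboxylate, via oxonium ylide 7 (not isolated), via oxocarbenium enolate zwitterion 8 (not isolated)
Conditions: [Cu(MeCN)4]PF6 (5 mol %), t-Bu-box (6 mol %, its enantiomer chosen for the 2R,3S product), 4 Å MS, CH2Cl2, 23 °C, 6 added by syringe pump over 8 h
Reagents that add atoms: none
Why: Proposed new method: the copper carbene formed from 6 is attacked by O4 of 5 to give the copper-associated oxonium ylide 7; the closest known reaction types are the copper-catalysed enantioselective ring expansion of 2-aryloxetanes to tetrahydrofurans and the rhodium-catalysed expansion of 2-aryl-1,3-dioxolanes to 1,4-dioxanes with diazoesters, both [1,2]-Stevens shifts of oxonium ylides, neither shown on a benzodioxole or with convergence of a racemic acetal. Heterolysis of the O4–C2 bond of 7 is driven by the cation it leaves, an oxocarbenium ion stabilised by O1 and by the para-silyloxyaryl ring, and gives zwitterion 8, in which a ligand-bearing copper enolate and the planar cation are held together by ring A. Bonding of the enolate carbon to C2 closes the 1,4-dioxane in a 6-(enolexo)-endo-trig mode and completes the net [1,2]-shift, creating O4–C3 and C2–C3. C3 is set by the enolate face that the chiral bisoxazoline leaves open (catalyst control), and C2 by the cation face chosen in a chair-like closing transition state that places aryl and the bulky tert-butyl ester trans-diequatorial (relative control from C3). Because C2 is planar in 8, both enantiomers of 5 should give the same product. Regioselectivity for O4 over O1 is secured by the para ester, which draws the lone pair of O1 into conjugation and leaves O4 the more basic oxygen. Ylide formation is favoured over arene cyclopropanation, acetal C–H insertion and carbene dimerisation by the use of monovalent copper instead of a dirhodium carboxylate, slow addition of 6 and the bulky silyl ether beside the most electron-rich ring positions. Enantioselectivity needs ring closure to be faster than loss of copper from the enolate, which the intramolecular, ion-paired nature of 8 favours.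

**Step 5**
Reactants: 9 3-tert-butyl 6-methyl (2R,3S)-2-[3-methoxy-4-(triisopropylsilyloxy)phenyl]-2,3-dihydro-1,4-benzodioxine-3,6-dicarboxylate
Product: 10 [(2R,3R)-2-[3-methoxy-4-(triisopropylsilyloxy)phenyl]-2,3-dihydro-1,4-benzodioxine-3,6-diyl]dimethanol
Conditions: LiAlH4, THF, 0 °C; aqueous potassium sodium tartrate
Reagents that add atoms: none
Why: Hydride reduction of both esters with LiAlH4; at 0 °C carbonyl addition should outrun deprotonation at C3, as in reductions of related 3-aryl-1,4-benzodioxane-2-carboxylates, so neither stereocentre is touched. The diol offers a point for crystallisation if the enantiomeric purity needs raising.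

**Step 6**
Reactants: 10 [(2R,3R)-2-[3-methoxy-4-(triisopropylsilyloxy)phenyl]-2,3-dihydro-1,4-benzodioxine-3,6-diyl]dimethanol
Product: 11 (2R,3R)-3-(hydroxymethyl)-2-[3-methoxy-4-(triisopropylsilyloxy)phenyl]-2,3-dihydro-1,4-benzodioxine-6-carbaldehyde
Conditions: activated MnO2 (excess), CH2Cl2, 23 °C
Reagents that add atoms: none
Why: Chemoselective oxidation with activated MnO2, which converts benzylic alcohols to aldehydes and leaves saturated primary alcohols alone, so only the ring A hydroxymethyl reacts and no carboxylic acid is formed.

**Step 7**
Reactants: 11 (2R,3R)-3-(hydroxymethyl)-2-[3-methoxy-4-(triisopropylsilyloxy)phenyl]-2,3-dihydro-1,4-benzodioxine-6-carbaldehyde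
Product: 13 (E)-3-[(2R,3R)-3-(hydroxymethyl)-2-[3-methoxy-4-(triisopropylsilyloxy)phenyl]-2,3-dihydro-1,4-benzodioxin-6-yl]prop-2-enoic acid, via arylidenemalonic acid 12 (not isolated)
Conditions: malonic acid, piperidine (cat.), pyridine, 80 °C
Reagents that add atoms: malonic acid, OC(=O)CC(=O)O
Why: Knoevenagel–Doebner condensation: the aldehyde condenses with malonic acid under amine catalysis to 12, which decarboxylates in hot pyridine to the (E)-cinnamic acid, the thermodynamically preferred geometry. The phenol stays silylated, so no quinone methide can form from C2 in the hot basic medium, and the free primary alcohol does not interfere.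

**Step 8**
Reactants: 13 (E)-3-[(2R,3R)-3-(hydroxymethyl)-2-[3-methoxy-4-(triisopropylsilyloxy)phenyl]-2,3-dihydro-1,4-benzodioxin-6-yl]prop-2-enoic acid
Product: 14 (E)-3-[(2R,3R)-2-(4-hydroxy-3-methoxyphenyl)-3-(hydroxymethyl)-2,3-dihydro-1,4-benzodioxin-6-yl]prop-2-enoic acid
Conditions: Bu4NF, AcOH, THF, 0 °C; dilute aqueous citric acid
Reagents that add atoms: none
Why: Fluoride-induced cleavage of the aryl silyl ether, driven by Si–F bond formation; acetic acid buffers the phenoxide so that the para-hydroxybenzyl aryl ether at C2 never meets free base, and the alkene, the acid and both stereocentres are unaffected.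

## Compound list

1 | vanillin (4-hydroxy-3-methoxybenzaldehyde) | COc1cc(C=O)ccc1O | starting material
2 | 3-methoxy-4-(triisopropylsilyloxy)benzaldehyde | COc1cc(C=O)ccc1O[Si](C(C)C)(C(C)C)C(C)C | intermediate
3 | [4-(dimethoxymethyl)-2-methoxyphenoxy]triisopropylsilane | COc1cc(C(OC)OC)ccc1O[Si](C(C)C)(C(C)C)C(C)C | intermediate
4 | methyl 3,4-dihydroxybenzoate | COC(=O)c1ccc(O)c(O)c1 | starting material
5 | methyl 2-[3-methoxy-4-(triisopropylsilyloxy)phenyl]-1,3-benzodioxole-5-carboxylate, racemic at C2 | COC(=O)c1ccc2OC(c3ccc(O[Si](C(C)C)(C(C)C)C(C)C)c(OC)c3)Oc2c1 | intermediate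
6 | tert-butyl diazoacetate | CC(C)(C)OC(=O)C=[N+]=[N-] | starting material
7 | oxonium ylide from 5 and the carbene of 6, at the oxygen meta to the ester (copper-associated; drawn without the metal) | COC(=O)c1ccc2OC(c3ccc(O[Si](C(C)C)(C(C)C)C(C)C)c(OC)c3)[O+]([CH-]C(=O)OC(C)(C)C)c2c1 | intermediate (not isolated)
8 | ring-opened zwitterion: aryl oxocarbenium ion on O1 and tert-butyl aryloxyacetate enolate on O4 (copper enolate; drawn without the metal) | COC(=O)c1ccc([O+]=Cc2ccc(O[Si](C(C)C)(C(C)C)C(C)C)c(OC)c2)c(OC=C([O-])OC(C)(C)C)c1 | intermediate (not isolated)
9 | 3-tert-butyl 6-methyl (2R,3S)-2-[3-methoxy-4-(triisopropylsilyloxy)phenyl]-2,3-dihydro-1,4-benzodioxine-3,6-dicarboxylate (trans) | COc1cc([C@H]2Oc3ccc(C(=O)OC)cc3O[C@@H]2C(=O)OC(C)(C)C)ccc1O[Si](C(C)C)(C(C)C)C(C)C | intermediate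
10 | [(2R,3R)-2-[3-methoxy-4-(triisopropylsilyloxy)phenyl]-2,3-dihydro-1,4-benzodioxine-3,6-diyl]dimethanol | COc1cc([C@H]2Oc3ccc(CO)cc3O[C@@H]2CO)ccc1O[Si](C(C)C)(C(C)C)C(C)C | intermediate
11 | (2R,3R)-3-(hydroxymethyl)-2-[3-methoxy-4-(triisopropylsilyloxy)phenyl]-2,3-dihydro-1,4-benzodioxine-6-carbaldehyde | COc1cc([C@H]2Oc3ccc(C=O)cc3O[C@@H]2CO)ccc1O[Si](C(C)C)(C(C)C)C(C)C | intermediate
12 | 2-{[(2R,3R)-3-(hydroxymethyl)-2-[3-methoxy-4-(triisopropylsilyloxy)phenyl]-2,3-dihydro-1,4-benzodioxin-6-yl]methylidene}propanedioic acid | COc1cc([C@H]2Oc3ccc(C=C(C(=O)O)C(=O)O)cc3O[C@@H]2CO)ccc1O[Si](C(C)C)(C(C)C)C(C)C | intermediate (not isolated)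
13 | (E)-3-[(2R,3R)-3-(hydroxymethyl)-2-[3-methoxy-4-(triisopropylsilyloxy)phenyl]-2,3-dihydro-1,4-benzodioxin-6-yl]prop-2-enoic acid | COc1cc([C@H]2Oc3ccc(/C=C/C(=O)O)cc3O[C@@H]2CO)ccc1O[Si](C(C)C)(C(C)C)C(C)C | intermediate
14 | (E)-3-[(2R,3R)-2-(4-hydroxy-3-methoxyphenyl)-3-(hydroxymethyl)-2,3-dihydro-1,4-benzodioxin-6-yl]prop-2-enoic acid | COc1cc([C@H]2Oc3ccc(/C=C/C(=O)O)cc3O[C@@H]2CO)ccc1O | target

## Step count and least certain steps

Total: 8 steps. Longest linear sequence: 8 steps (1 to 14); 4 and 6 are purchased and enter in steps 3 and 4.

**Step 4 (key step, proposed new method).**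
- What may go wrong:
  - Carbene attack at O1, which would lead to the regioisomeric benzodioxane with the heterocycle turned round.
  - Cyclopropanation or ring expansion of the electron-rich arenes, insertion into the acetal C–H bond, and carbene dimerisation.
  - Rearrangement of a copper-free ylide, which would be racemic.
  - Migration of C2 with retention inside a tight pair, before the cation becomes planar. One enantiomer of 5 would then enter the cis series and the convergence would fail.
- Repair within the strategy: a cis isomer with the catalyst-set C3 could be equilibrated at C2 by acid-induced ionisation and reclosure of the benzylic C2–O1 bond, which leaves C3 alone.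
- Fallback (known reactions only; sets out from 4 and 2, returns at 10):
  - The more acidic hydroxyl of 4, para to the ester, is benzylated (BnBr, K2CO3, DMF) to methyl 4-(benzyloxy)-3-hydroxybenzoate F1. This fixes which oxygen becomes O1.
  - Williamson alkylation of the remaining hydroxyl with (S)-4-benzyl-3-(bromoacetyl)-1,3-oxazolidin-2-one (K2CO3, MeCN) gives the aryloxyacetyl imide F2.
  - Its dibutylboron Z-enolate (Bu2BOTf, i-Pr2NEt, CH2Cl2, −78 °C) adds to aldehyde 2 in an Evans syn aldol reaction to give the (2S,3R)-aldol adduct F3. The carbon that becomes C3 already has its final configuration.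
  - Hydrogenolysis (H2, Pd/C, EtOAc) frees the phenol para to the ester, giving the hydroxy phenol F4.
  - BF3·OEt2 in CH2Cl2 at −20 °C ionises the benzylic alcohol to the silyloxy-stabilised cation, which the phenol captures to close the dioxane as the trans imide F5. This happens whichever configuration the aldol gave the benzylic carbon.
  - LiAlH4 in THF at 0 °C then reduces the imide and the methyl ester together to 10, and steps 6 to 8 follow.

**Step 3.**
- What may go wrong: the ester-bearing catechol is a weak nucleophile, so the exchange may stall at the open mixed acetal. The oxocarbenium ion may then be lost to arylation of electron-rich rings or to hydrolysis during isolation of the acid-labile acetal.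
- Fallback (sets out from 3, returns at 5): the same exchange is run with the more nucleophilic, purchased 4-bromocatechol to give 5-bromo-2-[3-methoxy-4-(triisopropylsilyloxy)phenyl]-1,3-benzodioxole F6. The ester is then introduced afterwards by palladium-catalysed methoxycarbonylation (Pd(OAc)2, Xantphos, CO, MeOH, Et3N, 70 °C), which gives 5.

**Step 5.**
- What may go wrong: deprotonation at C3 by the basic hydride may compete with carbonyl addition, followed by epimerisation or β-elimination of the O1 phenoxide (ring opening). The hindered tert-butyl ester may also reduce slowly.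
- Fallback (sets out from 9, returns at 10):
  - CF3CO2H in CH2Cl2 cleaves only the tert-butyl ester, giving (2R,3S)-6-(methoxycarbonyl)-2-[3-methoxy-4-(triisopropylsilyloxy)phenyl]-2,3-dihydro-1,4-benzodioxine-3-carboxylic acid F7.
  - BH3·THF reduces the acid, and not the aryl ester, under non-basic conditions to methyl (2R,3R)-3-(hydroxymethyl)-2-[3-methoxy-4-(triisopropylsilyloxy)phenyl]-2,3-dihydro-1,4-benzodioxine-6-carboxylate F8.
  - i-Bu2AlH in CH2Cl2 at −78 °C then reduces the remaining ester, with no acidic C3–H left beside a carbonyl, to 10.

**Step 7.**
- What may go wrong: partial loss of the silyl ether in the hot amine medium, then quinone methide formation at C2 and capture by piperidine. Condensation of the electron-rich aldehyde may also be slow.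
- Fallback (sets out from 11, returns at 14):
  - Wittig olefination with 2-(trimethylsilyl)ethyl (triphenylphosphoranylidene)acetate in CH2Cl2 at 23 °C, under neutral conditions, gives 2-(trimethylsilyl)ethyl (E)-3-[(2R,3R)-3-(hydroxymethyl)-2-[3-methoxy-4-(triisopropylsilyloxy)phenyl]-2,3-dihydro-1,4-benzodioxin-6-yl]prop-2-enoate F9.
  - Bu4NF in THF then removes the silyl ether and the silylethyl ester in one operation to give 14. This replaces steps 7 and 8.

## Further compounds

F1 | step 4 | methyl 4-(benzyloxy)-3-hydroxybenzoate | COC(=O)c1ccc(OCc2ccccc2)c(O)c1
F2 | step 4 | (4S)-4-benzyl-3-{[2-(benzyloxy)-5-(methoxycarbonyl)phenoxy]acetyl}-1,3-oxazolidin-2-one | COC(=O)c1ccc(OCc2ccccc2)c(OCC(=O)N3C(=O)OC[C@@H]3Cc4ccccc4)c1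
F3 | step 4 | (4S)-4-benzyl-3-[(2S,3R)-2-[2-(benzyloxy)-5-(methoxycarbonyl)phenoxy]-3-hydroxy-3-[3-methoxy-4-(triisopropylsilyloxy)phenyl]propanoyl]-1,3-oxazolidin-2-one | COC(=O)c1ccc(OCc2ccccc2)c(O[C@@H]([C@H](O)c5ccc(O[Si](C(C)C)(C(C)C)C(C)C)c(OC)c5)C(=O)N3C(=O)OC[C@@H]3Cc4ccccc4)c1
F4 | step 4 | (4S)-4-benzyl-3-[(2S,3R)-3-hydroxy-2-[2-hydroxy-5-(methoxycarbonyl)phenoxy]-3-[3-methoxy-4-(triisopropylsilyloxy)phenyl]propanoyl]-1,3-oxazolidin-2-one | COC(=O)c1ccc(O)c(O[C@@H]([C@H](O)c2ccc(O[Si](C(C)C)(C(C)C)C(C)C)c(OC)c2)C(=O)N3C(=O)OC[C@@H]3Cc4ccccc4)c1
F5 | step 4 | methyl (2R,3S)-3-{[(4S)-4-benzyl-2-oxo-1,3-oxazolidin-3-yl]carbonyl}-2-[3-methoxy-4-(triisopropylsilyloxy)phenyl]-2,3-dihydro-1,4-benzodioxine-6-carboxylate | COc1cc([C@H]2Oc3ccc(C(=O)OC)cc3O[C@@H]2C(=O)N4C(=O)OC[C@@H]4Cc5ccccc5)ccc1O[Si](C(C)C)(C(C)C)C(C)C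
F6 | step 3 | 5-bromo-2-[3-methoxy-4-(triisopropylsilyloxy)phenyl]-1,3-benzodioxole (racemic) | COc1cc(C2Oc3ccc(Br)cc3O2)ccc1O[Si](C(C)C)(C(C)C)C(C)C
F7 | step 5 | (2R,3S)-6-(methoxycarbonyl)-2-[3-methoxy-4-(triisopropylsilyloxy)phenyl]-2,3-dihydro-1,4-benzodioxine-3-carboxylic acid | COc1cc([C@H]2Oc3ccc(C(=O)OC)cc3O[C@@H]2C(=O)O)ccc1O[Si](C(C)C)(C(C)C)C(C)C
F8 | step 5 | methyl (2R,3R)-3-(hydroxymethyl)-2-[3-methoxy-4-(triisopropylsilyloxy)phenyl]-2,3-dihydro-1,4-benzodioxine-6-carboxylate | COc1cc([C@H]2Oc3ccc(C(=O)OC)cc3O[C@@H]2CO)ccc1O[Si](C(C)C)(C(C)C)C(C)C
F9 | step 7 | 2-(trimethylsilyl)ethyl (E)-3-[(2R,3R)-3-(hydroxymethyl)-2-[3-methoxy-4-(triisopropylsilyloxy)phenyl]-2,3-dihydro-1,4-benzodioxin-6-yl]prop-2-enoate | COc1cc([C@H]2Oc3ccc(/C=C/C(=O)OCC[Si](C)(C)C)cc3O[C@@H]2CO)ccc1O[Si](C(C)C)(C(C)C)C(C)C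
A1 | alternative 1 | methyl (E)-3-[(2R,3S)-2-(4-acetoxy-3-methoxyphenyl)-3-formyl-2,3-dihydro-1,4-benzodioxin-6-yl]prop-2-enoate | COc1cc([C@H]2Oc3ccc(/C=C/C(=O)OC)cc3O[C@@H]2C=O)ccc1OC(C)=O
A2 | alternative 1 | methyl (E)-3-[4-hydroxy-3-(2-oxoethoxy)phenyl]prop-2-enoate | COC(=O)/C=C/c1ccc(O)c(OCC=O)c1
A3 | alternative 1 | 4-formyl-2-methoxyphenyl acetate (vanillin acetate) | COc1cc(C=O)ccc1OC(C)=O
A4 | alternative 2 | [(2R,3R)-6-hydroxy-2-[3-methoxy-4-(4-methylbenzenesulfonyloxy)phenyl]-2,3-dihydro-1,4-benzodioxin-3-yl]methyl 2,2-dimethylpropanoate | COc1cc([C@H]2Oc3ccc(O)cc3O[C@@H]2COC(=O)C(C)(C)C)ccc1OS(=O)(=O)c1ccc(C)cc1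
A5 | alternative 2 | (2R,3R)-3-hydroxy-2-(3-hydroxyphenoxy)-3-[3-methoxy-4-(4-methylbenzenesulfonyloxy)phenyl]propyl 2,2-dimethylpropanoate | COc1cc([C@@H](O)[C@@H](COC(=O)C(C)(C)C)Oc2cccc(O)c2)ccc1OS(=O)(=O)c1ccc(C)cc1
A6 | alternative 3 | 4-[(2R,3R)-3-(tert-butoxymethyl)-6-(1,3-dioxolan-2-yl)-2,3-dihydro-1,4-benzodioxin-2-yl]-2-methoxyphenol | COc1cc([C@H]2Oc3ccc(C4OCCO4)cc3O[C@@H]2COC(C)(C)C)ccc1O
A7 | alternative 3 | (2R)-3-tert-butoxy-2-[5-(1,3-dioxolan-2-yl)-2-hydroxyphenoxy]-1-(4-hydroxy-3-methoxyphenyl)propan-1-ol, either epimer at C1 | COc1cc(C(O)[C@@H](COC(C)(C)C)Oc2cc(C3OCCO3)ccc2O)ccc1O
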